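**Strategy.** Everything rests on one oxidative annulation that closes both the dibenzo-fused seven-membered carbocycle and the dihydrofuran fused to it. The precursor is an (E)-4-hydroxystilbene whose resorcinol ring is tied through the CH2–CH(aryl) bridge (C8b–C7b) to the central benzene ring B, which keeps one free phenol. The step exploits the 4-hydroxyphenyl group on the O-bearing furan carbon C7a: two-electron oxidation makes the neighbouring carbon C8a the terminus of an extended quinone methide cation, ring B attacks it through C10b, ortho to its OH, and that OH then adds to C7a. C7b controls both new stereocentres; the second dihydrofuran and C7b are set earlier by asymmetric catalysis.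

Key step: step 13

Atom labels: C7a/C8a are the O-bearing and aryl-bearing carbons of the dihydrofuran in the seven-membered-ring half. C9a–C14a is the resorcinol ring on C8a (C10a bears C7b; C11a and C13a bear oxygen). C7b is the bridge CH with the 2,4-dioxygenated phenyl group and C8b the bridge CH2. C9b–C14b is the central ring B (C9b bears C8b, C10b bears C8a, C11b and C13b bear the two furan oxygens, C14b bears C8c). C7c/C8c are the O-bearing and aryl-bearing carbons of the second dihydrofuran.

Assumption: the chiral catalysts of steps 4 and 7 are named as the enantiomers expected to give the configurations drawn; if the sense of induction is the opposite, the antipodal catalyst is used.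

**Route**

Step 1
Reactants: 1 5-bromoresorcinol; 2 3,5-dimethoxybenzoic acid
Product: 3 (2-bromo-4,6-dihydroxyphenyl)(3,5-dimethoxyphenyl)methanone
Conditions: BF3·OEt2 (neat), 90 °C; aq. NaOAc work-up
Reagents that add atoms: none
Why: Friedel–Crafts acylation of the resorcinol should occur at C4 (para to one OH, ortho to the other), as it does with orcinol, the carbon between the two OH groups being the less reactive one.

Step 2
Reactants: 3 (2-bromo-4,6-dihydroxyphenyl)(3,5-dimethoxyphenyl)methanone; 4 4-methoxybenzyl chloride (2.4 equiv in all)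
Product: 5 [2-bromo-4,6-bis(4-methoxybenzyloxy)phenyl](3,5-dimethoxyphenyl)methanone
Conditions: 4 (2.4 equiv), K2CO3 (3 equiv), NaI (cat.), DMF, 60 °C
Reagents that add atoms: 4-methoxybenzyl chloride (second equivalent of 4), COc1ccc(CCl)cc1
Why: Twofold Williamson etherification, each phenol consuming one equivalent of the benzyl chloride (the free para phenol first, the carbonyl-chelated ortho phenol on warming); the ortho ether later supplies C7c with its aryl group and the para ether protects the C11b oxygen.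

Step 3
Reactants: 5 [2-bromo-4,6-bis(4-methoxybenzyloxy)phenyl](3,5-dimethoxyphenyl)methanone
Product: 6 hydrazone of ketone 5
Conditions: N2H4·H2O (excess), AcOH (cat.), EtOH, sealed tube, 100 °C
Reagents that add atoms: hydrazine (as hydrate), NN
Why: Condensation of the diaryl ketone with hydrazine (hydrazone formation); forcing conditions are chosen because the carbonyl group lies between two ortho substituents.

Step 4
Reactants: 6 hydrazone of ketone 5
Product: 8 (2S,3R)-4-bromo-3-(3,5-dimethoxyphenyl)-6-(4-methoxybenzyloxy)-2-(4-methoxyphenyl)-2,3-dihydrobenzofuran (cis), via diaryldiazomethane 7 (not isolated)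
Conditions: MnO2, CH2Cl2, 0 °C, filtration; then Rh2(R-PTAD)4 (dirhodium tetrakis[(R)-(1-adamantyl)(phthalimido)acetate], 1 mol %), CH2Cl2, −20 °C to rt
Reagents that add atoms: none
Why: Oxidation of the hydrazone to the diazo compound, then enantioselective intramolecular 1,5 C–H insertion of the donor/donor rhodium carbene into the benzylic C–H of the ortho ether; the chiral carboxylate catalyst should set C8c (3R), and the cis relationship is the kinetic outcome of the insertion.

Step 5
Reactants: 8 cis-dihydrobenzofuran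
Product: 9 (2R,3R)-4-bromo-3-(3,5-dimethoxyphenyl)-2-(4-methoxyphenyl)-2,3-dihydrobenzofuran-6-ol (trans)
Conditions: CF3CO2H/CH2Cl2 (1:4), C6Me5H, 0 °C to rt
Reagents that add atoms: none
Why: Acidolysis should remove the para-methoxybenzyl ether (cation trapped by pentamethylbenzene), while reversible ionization of the benzylic C7c–O bond epimerizes C7c to the more stable 2,3-trans isomer and leaves C8c untouched.

Step 6
Reactants: 10 2,4-dimethoxybenzaldehyde; 11 (triphenylphosphoranylidene)acetaldehyde
Product: 12 (E)-3-(2,4-dimethoxyphenyl)prop-2-enal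
Conditions: toluene, 80 °C
Reagents that add atoms: none
Why: Wittig olefination with a stabilized ylide should give the E-enal.

Step 7
Reactants: 12 (E)-3-(2,4-dimethoxyphenyl)prop-2-enal; 13 3,5-dimethoxyphenol
Product: 14 (4S)-4-(2,4-dimethoxyphenyl)-5,7-dimethoxychroman-2-ol (anomer mixture)
Conditions: (S)-α,α-diphenylprolinol trimethylsilyl ether (20 mol %), PhCO2H (20 mol %), toluene, 0 °C to rt
Reagents that add atoms: none
Why: Organocatalytic Friedel–Crafts alkylation/hemiacetalization under iminium activation; the phenol should add through its carbon ortho to OH to the unshielded face of the E-iminium β-carbon, which sets C7b (S).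

Step 8
Reactants: 14 (4S)-4-(2,4-dimethoxyphenyl)-5,7-dimethoxychroman-2-ol
Product: 15 (4S)-4-(2,4-dimethoxyphenyl)-5,7-dimethoxychroman-2-one
Conditions: Pr4N[RuO4] (5 mol %), N-methylmorpholine N-oxide, 4 Å molecular sieves, CH2Cl2, rt
Reagents that add atoms: none
Why: Ley–Griffith oxidation of the lactol to the lactone under neutral conditions that should not touch the electron-rich arenes or C7b.

Step 9
Reactants: 15 (4S)-4-(2,4-dimethoxyphenyl)-5,7-dimethoxychroman-2-one
Product: 17 (3S)-3-(2,4-dimethoxyphenyl)-3-[2,4-dimethoxy-6-(trifluoromethylsulfonyloxy)phenyl]propanoic acid, via dipotassium phenoxide carboxylate 16 (not isolated)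
Conditions: KOSiMe3 (2.2 equiv), THF, rt; then PhNTf2, 0 °C to rt; 1 M HCl work-up
Reagents that add atoms: potassium trimethylsilanolate, C[Si](C)(C)[O-].[K+]; N-phenylbis(trifluoromethanesulfonimide), O=S(=O)(N(c1ccccc1)S(=O)(=O)C(F)(F)F)C(F)(F)F
Why: Silanolate opening of the aryl lactone, then selective O-sulfonylation of the phenoxide (the carboxylate is a poor nucleophile towards PhNTf2); this blocks relactonization and installs the handle for the later stilbene coupling.

Step 10
Reactants: 17 triflate acid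
Product: 18 1,3-dioxoisoindolin-2-yl (3S)-3-(2,4-dimethoxyphenyl)-3-[2,4-dimethoxy-6-(trifluoromethylsulfonyloxy)phenyl]propanoate
Conditions: N-hydroxyphthalimide, N,N'-diisopropylcarbodiimide, DMAP (cat.), CH2Cl2, rt
Reagents that add atoms: N-hydroxyphthalimide, O=C1c2ccccc2C(=O)N1O
Why: Steglich-type esterification should give the redox-active ester needed for decarboxylative coupling.

Step 11
Reactants: 18 redox-active ester; 9 (2R,3R)-bromophenol
Product: 19 2-[(1S)-1-(2,4-dimethoxyphenyl)-2-[(2R,3R)-3-(3,5-dimethoxyphenyl)-6-hydroxy-2-(4-methoxyphenyl)-2,3-dihydrobenzofuran-4-yl]ethyl]-3,5-dimethoxyphenyl trifluoromethanesulfonate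
Conditions: NiBr2(dme) (10 mol %), 4,4'-di-tert-butyl-2,2'-bipyridine (10 mol %), Zn powder, NaI (cat.), DMA, 40 °C
Reagents that add atoms: none
Why: Nickel-catalysed decarboxylative cross-electrophile coupling, in which reduction of the ester releases CO2 and the primary C8b radical, captured by the arylnickel species formed from the C9b–Br bond; free OH and aryl triflate groups are expected to be tolerated, and no stereocentre is involved.

Step 12
Reactants: 19 aryl triflate; 20 4-acetoxystyrene
Product: 22 4-[(E)-2-{2-[(1S)-1-(2,4-dimethoxyphenyl)-2-[(2R,3R)-3-(3,5-dimethoxyphenyl)-6-hydroxy-2-(4-methoxyphenyl)-2,3-dihydrobenzofuran-4-yl]ethyl]-3,5-dimethoxyphenyl}ethenyl]phenol, via acetoxystilbene 21 (not isolated)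
Conditions: Pd(PPh3)2Cl2 (5 mol %), LiCl, Et3N, DMF, 100 °C; then K2CO3, MeOH, rt
Reagents that add atoms: none
Why: Mizoroki–Heck reaction of the aryl triflate (chloride additive, neutral pathway) should give the E-stilbene by syn insertion and syn β-hydride elimination, and methanolysis then frees the stilbene phenol.

Step 13
Reactants: 22 (E)-4-hydroxystilbene with free C11b–OH
Product: 24 heptamethyl ether of the target with free 4-OH on the C7a aryl group (7aS,8aS,7bS,7cR,8cR), via para-quinone methide 23 (not isolated)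
Conditions: PhI(OAc)2 (1.05 equiv, slow addition), (CF3)2CHOH/CH2Cl2, 1 mM, −20 °C
Reagents that add atoms: none
Why: PhI(OAc)2 should oxidize the only conjugated phenol, the 4-hydroxystilbene, by two electrons to an extended quinone methide cation with its positive end at C8a; C10b of ring B, the one arene carbon within reach that is activated twice (ortho to the free OH, para to the other furan oxygen), attacks C8a in a Friedel–Crafts step (7-exo-trig onto the C8a=C7a bond), and rearomatization leaves the para-quinone methide 23, to whose exocyclic carbon C7a the neighbouring phenol then adds (5-exo-trig oxa-Michael addition). The closest known reaction type is the biomimetic oxidative coupling of resveratrol to the ε-viniferin dihydrobenzofuran, run here intramolecularly. C8a is set by C7b: in the forming cycloheptadiene the C7b aryl group should sit pseudoaxial to avoid the methoxy group on C11a, and the quinone methide arm should take the face opposite to that aryl group, which places H8a and H7b trans as in the target. C7a follows from the reversible oxa-Michael addition, which should settle on the 2,3-trans dihydrofuran. The step needs chemoselective oxidation and intramolecular capture: the methyl ethers leave a single readily oxidized phenol, the unactivated carbons of the other arenes (for example C6 of the dimethoxyphenyl group on C7b, meta to both ethers) should not compete, and high dilution in the non-nucleophilic fluoro alcohol should suppress dimerization and solvent capture.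

Step 14
Reactants: 24 heptamethyl ether
Product: 25 CNP0154047.3 (target)
Conditions: BBr3 (excess), CH2Cl2, −78 °C to rt; then MeOH, H2O
Reagents that add atoms: none
Why: Exhaustive Lewis acid cleavage of the seven aryl methyl ethers; C8a, C8c and C7b cannot epimerize, and C7a and C7c, should their benzylic C–O bonds ionize, should reclose to the trans-dihydrofurans.

**Compound list**

1 | 5-bromoresorcinol | Oc1cc(O)cc(Br)c1 | starting material
2 | 3,5-dimethoxybenzoic acid | COc1cc(OC)cc(c1)C(O)=O | starting material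
3 | (2-bromo-4,6-dihydroxyphenyl)(3,5-dimethoxyphenyl)methanone | COc1cc(OC)cc(c1)C(=O)c1c(O)cc(O)cc1Br | intermediate
4 | 4-methoxybenzyl chloride | COc1ccc(CCl)cc1 | starting material
5 | [2-bromo-4,6-bis(4-methoxybenzyloxy)phenyl](3,5-dimethoxyphenyl)methanone | COc1ccc(COc2cc(OCc3ccc(OC)cc3)c(C(=O)c3cc(OC)cc(OC)c3)c(Br)c2)cc1 | intermediate
6 | hydrazone of ketone 5 | NN=C(c1cc(OC)cc(OC)c1)c1c(OCc2ccc(OC)cc2)cc(OCc2ccc(OC)cc2)cc1Br | intermediate
7 | [2-bromo-4,6-bis(4-methoxybenzyloxy)phenyl](3,5-dimethoxyphenyl)diazomethane | [N-]=[N+]=C(c1cc(OC)cc(OC)c1)c1c(OCc2ccc(OC)cc2)cc(OCc2ccc(OC)cc2)cc1Br | intermediate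
8 | (2S,3R)-4-bromo-3-(3,5-dimethoxyphenyl)-6-(4-methoxybenzyloxy)-2-(4-methoxyphenyl)-2,3-dihydrobenzofuran (cis) | Brc1cc(OCc3ccc(OC)cc3)cc2c1[C@@H](c1cc(OC)cc(OC)c1)[C@@H](c1ccc(OC)cc1)O2 | intermediate
9 | (2R,3R)-4-bromo-3-(3,5-dimethoxyphenyl)-2-(4-methoxyphenyl)-2,3-dihydrobenzofuran-6-ol (trans) | Brc1cc(O)cc2c1[C@@H](c1cc(OC)cc(OC)c1)[C@H](c1ccc(OC)cc1)O2 | intermediate
10 | 2,4-dimethoxybenzaldehyde | COc1ccc(C=O)c(OC)c1 | starting material
11 | (triphenylphosphoranylidene)acetaldehyde | O=CC=P(c1ccccc1)(c1ccccc1)c1ccccc1 | starting material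
12 | (E)-3-(2,4-dimethoxyphenyl)prop-2-enal | COc1ccc(/C=C/C=O)c(OC)c1 | intermediate
13 | 3,5-dimethoxyphenol | COc1cc(O)cc(OC)c1 | starting material
14 | (4S)-4-(2,4-dimethoxyphenyl)-5,7-dimethoxychroman-2-ol (anomer mixture) | COc1cc(OC)c2c(c1)OC(O)C[C@H]2c1ccc(OC)cc1OC | intermediate
15 | (4S)-4-(2,4-dimethoxyphenyl)-5,7-dimethoxychroman-2-one | COc1cc(OC)c2c(c1)OC(=O)C[C@H]2c1ccc(OC)cc1OC | intermediate
16 | dipotassium (3S)-3-(2,4-dimethoxyphenyl)-3-(2,4-dimethoxy-6-oxidophenyl)propanoate | [K+].[K+].[O-]C(=O)C[C@@H](c1ccc(OC)cc1OC)c1c([O-])cc(OC)cc1OC | intermediate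
17 | (3S)-3-(2,4-dimethoxyphenyl)-3-[2,4-dimethoxy-6-(trifluoromethylsulfonyloxy)phenyl]propanoic acid | OC(=O)C[C@@H](c1ccc(OC)cc1OC)c1c(OS(=O)(=O)C(F)(F)F)cc(OC)cc1OC | intermediate
18 | 1,3-dioxoisoindolin-2-yl ester of acid 17 | O=C(C[C@@H](c1ccc(OC)cc1OC)c1c(OS(=O)(=O)C(F)(F)F)cc(OC)cc1OC)ON1C(=O)c2ccccc2C1=O | intermediate
19 | 2-[(1S)-1-(2,4-dimethoxyphenyl)-2-[(2R,3R)-3-(3,5-dimethoxyphenyl)-6-hydroxy-2-(4-methoxyphenyl)-2,3-dihydrobenzofuran-4-yl]ethyl]-3,5-dimethoxyphenyl trifluoromethanesulfonate | FC(F)(F)S(=O)(=O)Oc1cc(OC)cc(OC)c1[C@H](c1ccc(OC)cc1OC)Cc1cc(O)cc2c1[C@@H](c1cc(OC)cc(OC)c1)[C@H](c1ccc(OC)cc1)O2 | intermediate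
20 | 4-acetoxystyrene | CC(=O)Oc1ccc(C=C)cc1 | starting material
21 | acetate of stilbene phenol 22 | CC(=O)Oc1ccc(/C=C/c2cc(OC)cc(OC)c2[C@H](c2ccc(OC)cc2OC)Cc2cc(O)cc3c2[C@@H](c2cc(OC)cc(OC)c2)[C@H](c2ccc(OC)cc2)O3)cc1 | intermediate
22 | 4-[(E)-2-{2-[(1S)-1-(2,4-dimethoxyphenyl)-2-[(2R,3R)-3-(3,5-dimethoxyphenyl)-6-hydroxy-2-(4-methoxyphenyl)-2,3-dihydrobenzofuran-4-yl]ethyl]-3,5-dimethoxyphenyl}ethenyl]phenol | Oc1ccc(/C=C/c2cc(OC)cc(OC)c2[C@H](c2ccc(OC)cc2OC)Cc2cc(O)cc3c2[C@@H](c2cc(OC)cc(OC)c2)[C@H](c2ccc(OC)cc2)O3)cc1 | intermediate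
23 | para-quinone methide with the seven-membered ring closed (C8a–C10b bond formed, C7a exocyclic to the cyclohexadienone, C11b–OH free) | O=C1C=CC(=C[C@H]2c3cc(OC)cc(OC)c3[C@H](c3ccc(OC)cc3OC)Cc3c2c(O)cc2c3[C@@H](c3cc(OC)cc(OC)c3)[C@H](c3ccc(OC)cc3)O2)C=C1 | intermediate
24 | heptamethyl ether of the target with free 4-OH on the C7a aryl group (7aS,8aS,7bS,7cR,8cR) | Oc1ccc([C@H]2Oc3cc4c(c5c3[C@@H]2c2cc(OC)cc(OC)c2[C@H](c2ccc(OC)cc2OC)C5)[C@@H](c2cc(OC)cc(OC)c2)[C@H](c2ccc(OC)cc2)O4)cc1 | intermediate
25 | CNP0154047.3 (7aS,8aS,7bS,7cR,8cR) | Oc1ccc([C@H]2Oc3cc4c(c5c3[C@@H]2c2cc(O)cc(O)c2[C@H](c2ccc(O)cc2O)C5)[C@@H](c2cc(O)cc(O)c2)[C@H](c2ccc(O)cc2)O4)cc1 | target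

**Step count.** 14 steps in total. The longest linear sequence is 9 steps (steps 1–5, then 11–14; the branch of steps 6–10, then 11–14, is equally long).

**Steps most likely to fail**

1. Step 13. Intermolecular coupling of the oxidized stilbene may outrun ring closure, or the new C–C bond may form on the wrong face at C8a. Fallback, from 19 to 25: the C–C bond is made by palladium and the C–O bond by acid, in separate steps. Heck reaction of 19 with 4-methoxystyrene (conditions of step 12 without the methanolysis) gives the methoxystilbene F1. Iodination of its single phenol at C10b, ortho to the hydroxyl and para to the furan oxygen (I2, morpholine, CH2Cl2), gives the ortho-iodophenol F2. An intramolecular 7-exo Heck reaction (Pd(OAc)2, P(o-tol)3, Et3N, DMF, 90 °C) closes the seven-membered ring and leaves the exocyclic benzylidene F3. Catalytic CF3SO3H in toluene should protonate C8a and let the phenol add to the para-methoxybenzylic cation at C7a (acid-catalysed hydroalkoxylation, thermodynamic control) to give the octamethyl ether F4. BBr3 as in step 14 then brings the route back at 25.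

2. Step 4. Insertion may be slow, or enantio- and diastereocontrol may be lost, because the carbene carbon lies between two ortho substituents. Fallback, from 6 to 9: resolution replaces asymmetric catalysis. The diazo compound 7 is made as in step 4 and decomposed with achiral Rh2(OAc)4 to the racemate, that is 8 together with ent-8 F5. The acid step (conditions of step 5) gives 9 together with ent-9 F6. (S)-1-Phenylethyl isocyanate (Et3N, CH2Cl2) converts the two phenols into the (2R,3R)-carbamate F7 and the (2S,3S)-carbamate F8, which are separated by chromatography or crystallization. K2CO3 in MeOH cleaves F7 and returns 9.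

3. Step 11. Oxidative addition into the hindered, electron-rich aryl bromide may be slow, so that the alkyl radical is lost to reduction, dimerization or a 1,2-aryl shift before it is captured, or nickel may insert into the aryl triflate. Fallback, from 9 and 18 to 19: the polarity of the aryl partner is reversed, so that radical capture no longer waits for an oxidative addition. Silylation of 9 (t-BuMe2SiCl, imidazole, DMF) gives the silyl ether F9. Bromine–lithium exchange (t-BuLi, THF, −78 °C) and ZnCl2 give the arylzinc chloride F10, which is coupled with 18 in an iron-catalysed decarboxylative Negishi-type reaction (Fe(acac)3, 1,2-bis(diphenylphosphino)benzene, THF) to the coupled silyl ether F11. Et3N·3HF removes the silyl group and returns 19.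

**Further compounds**

F1 | step 13 | 4-methoxystilbene analogue of 22 (methyl ether at the stilbene phenol, C11b–OH free) | COc1ccc(/C=C/c2cc(OC)cc(OC)c2[C@H](c2ccc(OC)cc2OC)Cc2cc(O)cc3c2[C@@H](c2cc(OC)cc(OC)c2)[C@H](c2ccc(OC)cc2)O3)cc1
F2 | step 13 | C10b-iodo derivative of F1 | COc1ccc(/C=C/c2cc(OC)cc(OC)c2[C@H](c2ccc(OC)cc2OC)Cc2c(I)c(O)cc3c2[C@@H](c2cc(OC)cc(OC)c2)[C@H](c2ccc(OC)cc2)O3)cc1
F3 | step 13 | exocyclic 4-methoxybenzylidene at C8a of the closed seven-membered ring (alkene geometry not defined, C11b–OH free) | COc1ccc(C=C2c3cc(OC)cc(OC)c3[C@H](c3ccc(OC)cc3OC)Cc3c2c(O)cc2c3[C@@H](c3cc(OC)cc(OC)c3)[C@H](c3ccc(OC)cc3)O2)cc1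
F4 | step 13 | octamethyl ether of the target (7aS,8aS,7bS,7cR,8cR) | COc1ccc([C@H]2Oc3cc4c(c5c3[C@@H]2c2cc(OC)cc(OC)c2[C@H](c2ccc(OC)cc2OC)C5)[C@@H](c2cc(OC)cc(OC)c2)[C@H](c2ccc(OC)cc2)O4)cc1
F5 | step 4 | ent-8, (2R,3S)-4-bromo-3-(3,5-dimethoxyphenyl)-6-(4-methoxybenzyloxy)-2-(4-methoxyphenyl)-2,3-dihydrobenzofuran | Brc1cc(OCc3ccc(OC)cc3)cc2c1[C@H](c1cc(OC)cc(OC)c1)[C@H](c1ccc(OC)cc1)O2
F6 | step 4 | ent-9, (2S,3S)-4-bromo-3-(3,5-dimethoxyphenyl)-2-(4-methoxyphenyl)-2,3-dihydrobenzofuran-6-ol | Brc1cc(O)cc2c1[C@H](c1cc(OC)cc(OC)c1)[C@@H](c1ccc(OC)cc1)O2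
F7 | step 4 | N-[(1S)-1-phenylethyl]carbamate of 9 | Brc1cc(OC(=O)N[C@@H](C)c3ccccc3)cc2c1[C@@H](c1cc(OC)cc(OC)c1)[C@H](c1ccc(OC)cc1)O2
F8 | step 4 | N-[(1S)-1-phenylethyl]carbamate of ent-9 | Brc1cc(OC(=O)N[C@@H](C)c3ccccc3)cc2c1[C@H](c1cc(OC)cc(OC)c1)[C@@H](c1ccc(OC)cc1)O2
F9 | step 11 | tert-butyldimethylsilyl ether of 9 | Brc1cc(O[Si](C)(C)C(C)(C)C)cc2c1[C@@H](c1cc(OC)cc(OC)c1)[C@H](c1ccc(OC)cc1)O2
F10 | step 11 | arylzinc chloride from F9 | Cl[Zn]c1cc(O[Si](C)(C)C(C)(C)C)cc2c1[C@@H](c1cc(OC)cc(OC)c1)[C@H](c1ccc(OC)cc1)O2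
F11 | step 11 | tert-butyldimethylsilyl ether of 19 | FC(F)(F)S(=O)(=O)Oc1cc(OC)cc(OC)c1[C@H](c1ccc(OC)cc1OC)Cc1cc(O[Si](C)(C)C(C)(C)C)cc2c1[C@@H](c1cc(OC)cc(OC)c1)[C@H](c1ccc(OC)cc1)O2
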